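**Plan**

1. The only ring is the 42-membered lactone (C1–C41 plus the ring oxygen). It is cut at C27–C28: C27 is a ring carbinol carbon with CH2 neighbours on both sides, and C28 heads the (CH2)3 tether to C31. A C27 aldehyde and a primary C28 iodide can therefore be joined by an alkylchromium addition that closes the ring, creates the C27 hydroxyl and sets C27 in one event, leaving no extra unsaturation or oxygen to remove.
2. Further cuts are C2=C3 (Z-selective HWE of a C41 phosphonoacetate with a C3 enal), C19–C20 (Ni/Cr alkenyl addition) and C39–C40 (acetylide plus epoxide). This gives four fragments: West C3–C19, East C20–C27, alkyne C28–C39 and side-chain epoxide C40–C50.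
3. Forward order: West + East give the North enal; alkyne + epoxide give the South iodide–phosphonate; HWE joins North and South; PMB removal, oxidation, ring closure at C27–C28, global desilylation.
4. Stereochemistry: the all-anti C7–C17 hexol comes from three rounds of Krische allylation (catalyst control, ligand antipode alternated); C17/C18 and C42/C43 from Brown crotylborations; C19 from Felkin–Anh addition; C23 from Krische allylation; C31 from the L-glutamic acid lactone and C49 from (R)-propylene oxide (chiral pool); C41 from a 1,3-syn iodocarbonate cyclisation; C27 from a chiral sulfonamide ligand on chromium.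
5. Alkenes: 4Z by Still–Gennari olefination, 20Z from a (Z)-2-iodoalkene (Stork–Zhao-type), 2Z by the HWE union, 38Z by Lindlar reduction.

Key step: step 46

**Remarks**

- The target SMILES is read as 2Z,4Z,20Z,38Z and 7S,9R,11S,13R,15S,17R,18R,19S,23R,27R,31R,41S,42S,43R,49R. Fragment names use the target's atom numbers (C1 lactone carbonyl, C41 carries the ring oxygen, C42–C50 side chain); "as in the target" means the same spatial arrangement at that carbon. TBS = tert-butyldimethylsilyl, PMB = 4-methoxybenzyl.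
- Assumption: (S)-Cl,MeO-BIPHEP is taken to give the (4S,6S)-diol in step 1; the ligand choices in steps 4, 8 and 18 follow from the same facial sense.
- Assumption: the (4R)-oxazoline–sulfonamide ligand of step 46 is taken to direct the alkyl group to the Re face of the C27 aldehyde; if the sense is the reverse, its enantiomer is used.

**Route**

Step 1
Reactants: 1 propane-1,3-diol
Product: 2 (4S,6S)-nona-1,8-diene-4,6-diol
Conditions: allyl acetate, [Ir(cod)Cl]2 (5 mol%), (S)-Cl,MeO-BIPHEP, 4-chloro-3-nitrobenzoic acid, Cs2CO3, 1,4-dioxane, 90 °C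
Reagents that add atoms: allyl acetate (C=CCOC(C)=O)
Why: Two-directional Krische carbonyl allylation from the alcohol oxidation level should give the C2-symmetric anti diol, both carbinol centres (C11, C13) being set by the chiral cyclometallated iridium catalyst.

Step 2
Reactants: 2 (4S,6S)-nona-1,8-diene-4,6-diol
Product: 3 (4S,6S)-4,6-bis(TBS-oxy)nona-1,8-diene
Conditions: TBSCl, imidazole, DMF, rt
Reagents that add atoms: tert-butyldimethylsilyl chloride (CC(C)(C)[Si](C)(C)Cl)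
Why: Standard silyl ether formation protects both secondary alcohols before ozonolysis.

Step 3
Reactants: 3 (4S,6S)-4,6-bis(TBS-oxy)nona-1,8-diene
Product: 5 (3S,5S)-3,5-bis(TBS-oxy)heptane-1,7-diol, via dialdehyde 4 (not isolated)
Conditions: O3, CH2Cl2/MeOH, −78 °C; then NaBH4, −78 → 0 °C
Reagents that add atoms: ozone ([O-][O+]=O)
Why: Ozonolysis with reductive work-up should cleave both terminal alkenes to the primary alcohols at C9 and C15 without touching the silyl ethers.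

Step 4
Reactants: 5 (3S,5S)-3,5-bis(TBS-oxy)heptane-1,7-diol
Product: 6 (4R,6S,8S,10R)-6,8-bis(TBS-oxy)trideca-1,12-diene-4,10-diol
Conditions: allyl acetate, [Ir(cod)Cl]2, (R)-Cl,MeO-BIPHEP, 4-chloro-3-nitrobenzoic acid, Cs2CO3, 1,4-dioxane, 90 °C
Reagents that add atoms: allyl acetate (C=CCOC(C)=O)
Why: A second two-directional Krische allylation with the antipodal ligand should set C9 and C15 anti to C11 and C13 under catalyst control.

Step 5
Reactants: 6 (4R,6S,8S,10R)-6,8-bis(TBS-oxy)trideca-1,12-diene-4,10-diol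
Product: 7 (4R,6S,8S,10R)-4,6,8,10-tetrakis(TBS-oxy)trideca-1,12-diene
Conditions: TBSOTf, 2,6-lutidine, CH2Cl2, −78 → 0 °C
Reagents that add atoms: tert-butyldimethylsilyl triflate (CC(C)(C)[Si](C)(C)OS(=O)(=O)C(F)(F)F)
Why: Silylation of the two hindered secondary alcohols with the silyl triflate is routine.

Step 6
Reactants: 7 (4R,6S,8S,10R)-4,6,8,10-tetrakis(TBS-oxy)trideca-1,12-diene
Product: 9 (3R,5S,7S,9R)-3,5,7,9-tetrakis(TBS-oxy)undecane-1,11-diol, via dialdehyde 8 (not isolated)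
Conditions: O3, CH2Cl2/MeOH, −78 °C; then NaBH4, −78 → 0 °C
Reagents that add atoms: ozone ([O-][O+]=O)
Why: Ozonolysis with reductive work-up should give the C2-symmetric C7–C17 diol.

Step 7
Reactants: 9 (3R,5S,7S,9R)-3,5,7,9-tetrakis(TBS-oxy)undecane-1,11-diol
Product: 10 (3R,5S,7S,9R)-3,5,7,9,11-pentakis(TBS-oxy)undecan-1-ol
Conditions: NaH (1 equiv), THF, 0 °C; TBSCl (1 equiv); recovered 9 and bis-ether recycled
Reagents that add atoms: tert-butyldimethylsilyl chloride (CC(C)(C)[Si](C)(C)Cl)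
Why: Monosilylation through the monosodium alkoxide desymmetrises the diol; the two hydroxyls are homotopic, so only one mono-ether can form.

Step 8
Reactants: 10 (3R,5S,7S,9R)-3,5,7,9,11-pentakis(TBS-oxy)undecan-1-ol
Product: 11 C5–C17 homoallylic alcohol (C7–OH; C9, C11, C13, C15 and primary C17 OTBS; vinyl group on C6)
Conditions: allyl acetate, [Ir(cod)Cl]2, (S)-Cl,MeO-BIPHEP, 4-chloro-3-nitrobenzoic acid, Cs2CO3, THF, 100 °C
Reagents that add atoms: allyl acetate (C=CCOC(C)=O)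
Why: Krische allylation of the single primary alcohol should set C7 anti to C9 under catalyst control.

Step 9
Reactants: 11 C5–C17 homoallylic alcohol
Product: 12 C5–C17 hexakis-TBS ether (C7 OTBS)
Conditions: TBSOTf, 2,6-lutidine, CH2Cl2, −78 → 0 °C
Reagents that add atoms: tert-butyldimethylsilyl triflate (CC(C)(C)[Si](C)(C)OS(=O)(=O)C(F)(F)F)
Why: Routine silylation protects C7–OH before ozonolysis.

Step 10
Reactants: 12 C5–C17 hexakis-TBS ether
Product: 13 C5–C17 aldehyde (C5 = CHO)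
Conditions: O3, CH2Cl2, −78 °C; then PPh3
Reagents that add atoms: ozone ([O-][O+]=O)
Why: Ozonolysis of the only alkene should give the β-silyloxy aldehyde.

Step 11
Reactants: 13 C5–C17 aldehyde
Product: 14 C3–C17 ethyl (Z)-enoate (ethyl ester at C3, 4-methyl, 4Z)
Conditions: ethyl 2-[bis(2,2,2-trifluoroethoxy)phosphoryl]propanoate, KN(SiMe3)2, 18-crown-6, THF, −78 °C
Reagents that add atoms: ethyl 2-[bis(2,2,2-trifluoroethoxy)phosphoryl]propanoate (CCOC(=O)C(C)P(=O)(OCC(F)(F)F)OCC(F)(F)F)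
Why: Still–Gennari olefination should give the trisubstituted Z-enoate (C3 cis to C6) by fast elimination from the kinetic adduct.

Step 12
Reactants: 14 C3–C17 ethyl (Z)-enoate
Product: 15 C17 primary alcohol
Conditions: HF·pyridine, pyridine, THF, 0 °C
Reagents that add atoms: none
Why: Buffered HF·pyridine should cleave the unhindered primary silyl ether faster than the five secondary ones.

Step 13
Reactants: 15 C17 primary alcohol
Product: 16 C17 aldehyde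
Conditions: Dess–Martin periodinane, NaHCO3, CH2Cl2, 0 °C → rt
Reagents that add atoms: none
Why: Dess–Martin oxidation is mild enough for the β-silyloxy aldehyde and the Z-enoate.

Step 14
Reactants: 16 C17 aldehyde
Product: 17 C3–C19 anti-homoallylic alcohol (C17–OH, C18-methyl, vinyl group = C19 plus one CH2)
Conditions: (−)-Ipc2B[(E)-crotyl] (Ipc from (+)-α-pinene, stock solution), THF/Et2O, −78 °C; then NaBO3·4H2O, rt
Reagents that add atoms: (−)-(E)-crotyldiisopinocampheylborane (C/C=C/CB([C@@H]1C[C@@H]2C[C@H]([C@H]1C)C2(C)C)[C@@H]1C[C@@H]2C[C@H]([C@H]1C)C2(C)C)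
Why: Brown (E)-crotylboration through a chair transition state should set C17 and C18 anti, with the absolute sense fixed by the reagent.

Step 15
Reactants: 17 C3–C19 anti-homoallylic alcohol
Product: 18 C17 TBS ether
Conditions: TBSOTf, 2,6-lutidine, CH2Cl2, −78 → 0 °C
Reagents that add atoms: tert-butyldimethylsilyl triflate (CC(C)(C)[Si](C)(C)OS(=O)(=O)C(F)(F)F)
Why: Routine silylation.

Step 16
Reactants: 18 C17 TBS ether
Product: 19 C3–C19 aldehyde (C19 = CHO)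
Conditions: O3, CH2Cl2, pyridine, −78 °C, stopped at consumption of 18; then PPh3
Reagents that add atoms: ozone ([O-][O+]=O)
Why: Ozonolysis should take the electron-rich terminal alkene well before the electron-poor trisubstituted enoate.

Step 17
Reactants: 20 pentane-1,5-diol
Product: 21 5-[(4-methoxybenzyl)oxy]pentan-1-ol
Conditions: NaH (1 equiv), PMBCl, Bu4NI, THF, 0 °C → rt
Reagents that add atoms: 4-methoxybenzyl chloride (COc1ccc(CCl)cc1)
Why: Williamson monoalkylation of the symmetric diol.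

Step 18
Reactants: 21 5-[(4-methoxybenzyl)oxy]pentan-1-ol
Product: 22 (R)-8-[(4-methoxybenzyl)oxy]oct-1-en-4-ol
Conditions: allyl acetate, [Ir(cod)Cl]2, (S)-Cl,MeO-BIPHEP, 4-chloro-3-nitrobenzoic acid, Cs2CO3, THF, 100 °C
Reagents that add atoms: allyl acetate (C=CCOC(C)=O)
Why: Krische allylation from the alcohol oxidation level should set C23 under catalyst control.

Step 19
Reactants: 22 (R)-8-[(4-methoxybenzyl)oxy]oct-1-en-4-ol
Product: 23 TBS ether of 22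
Conditions: TBSCl, imidazole, DMF, rt
Reagents that add atoms: tert-butyldimethylsilyl chloride (CC(C)(C)[Si](C)(C)Cl)
Why: Routine silylation.

Step 20
Reactants: 23 TBS ether of 22
Product: 24 (R)-3-(TBS-oxy)-7-[(4-methoxybenzyl)oxy]heptanal
Conditions: O3, CH2Cl2, −78 °C; then PPh3
Reagents that add atoms: ozone ([O-][O+]=O)
Why: Ozonolysis of the terminal alkene at low temperature should spare the PMB ether.

Step 21
Reactants: 24 (R)-3-(TBS-oxy)-7-[(4-methoxybenzyl)oxy]heptanal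
Product: 25 East vinyl iodide, 1-({[(5R,7Z)-5-(TBS-oxy)-8-iodonon-7-en-1-yl]oxy}methyl)-4-methoxybenzene
Conditions: [Ph3PEt]I, n-BuLi, THF, rt; I2, −78 °C; NaN(SiMe3)2, −20 °C; then 24, −78 °C
Reagents that add atoms: ethyltriphenylphosphonium iodide (CC[P+](c1ccccc1)(c1ccccc1)c1ccccc1.[I-]); iodine (II)
Why: Stork–Zhao-type Wittig olefination with the α-iodoethylidene ylide should give the (Z)-2-iodoalkene (iodine cis to C22).

Step 22
Reactants: 19 C3–C19 aldehyde; 25 East vinyl iodide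
Product: 26 C3–C27 allylic alcohol (C19–OH; 20Z)
Conditions: CrCl2 (8 equiv), NiCl2 (cat.), DMSO, rt
Reagents that add atoms: none
Why: Nozaki–Hiyama–Kishi coupling should retain the alkene geometry and add to the α-methyl aldehyde in the Felkin–Anh sense, reinforced by the 1,3-anti preference from the C17 silyloxy group, to give 18,19-syn/17,19-anti.

Step 23
Reactants: 26 C3–C27 allylic alcohol
Product: 27 C19 TBS ether
Conditions: TBSOTf, 2,6-lutidine, CH2Cl2, −78 → 0 °C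
Reagents that add atoms: tert-butyldimethylsilyl triflate (CC(C)(C)[Si](C)(C)OS(=O)(=O)C(F)(F)F)
Why: Routine silylation of the hindered allylic alcohol.

Step 24
Reactants: 27 C19 TBS ether
Product: 28 C3 allylic alcohol
Conditions: iBu2AlH, CH2Cl2, −78 °C; Rochelle salt work-up
Reagents that add atoms: none
Why: iBu2AlH reduces the enoate, the only ester present, to the allylic alcohol.

Step 25
Reactants: 28 C3 allylic alcohol
Product: 29 North (Z)-enal (C3 = CHO)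
Conditions: MnO2, CH2Cl2, rt, dark; used at once
Reagents that add atoms: none
Why: MnO2 oxidises only the allylic alcohol under neutral conditions, which should limit Z-to-E isomerisation.

Step 26
Reactants: 30 (R)-2-methyloxirane
Product: 31 (R)-non-8-en-2-ol
Conditions: hex-5-enylmagnesium bromide, CuI (10 mol%), THF, −30 °C
Reagents that add atoms: hex-5-enylmagnesium bromide (C=CCCCC[Mg]Br)
Why: Copper-catalysed Grignard opening at the epoxide CH2 leaves the C49 stereocentre from the chiral pool untouched.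

Step 27
Reactants: 31 (R)-non-8-en-2-ol
Product: 32 (R)-tert-butyldimethyl(non-8-en-2-yloxy)silane
Conditions: TBSCl, imidazole, DMF, rt
Reagents that add atoms: tert-butyldimethylsilyl chloride (CC(C)(C)[Si](C)(C)Cl)
Why: Routine silylation.

Step 28
Reactants: 32 (R)-tert-butyldimethyl(non-8-en-2-yloxy)silane
Product: 33 (R)-7-(TBS-oxy)octanal
Conditions: O3, CH2Cl2, −78 °C; then PPh3
Reagents that add atoms: ozone ([O-][O+]=O)
Why: Ozonolysis gives the C43 aldehyde.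

Step 29
Reactants: 33 (R)-7-(TBS-oxy)octanal
Product: 34 (3R,4R,10R)-10-(TBS-oxy)-3-methylundec-1-en-4-ol
Conditions: (−)-Ipc2B[(Z)-crotyl] (Ipc from (+)-α-pinene, stock solution), THF, −78 °C; then NaBO3·4H2O, rt
Reagents that add atoms: (−)-(Z)-crotyldiisopinocampheylborane (C/C=C\CB([C@@H]1C[C@@H]2C[C@H]([C@H]1C)C2(C)C)[C@@H]1C[C@@H]2C[C@H]([C@H]1C)C2(C)C)
Why: Brown (Z)-crotylboration through a chair transition state should set C42 and C43 syn, with the absolute sense fixed by the reagent.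

Step 30
Reactants: 34 (3R,4R,10R)-10-(TBS-oxy)-3-methylundec-1-en-4-ol
Product: 35 tert-butyl (3R,4R,10R)-10-(TBS-oxy)-3-methylundec-1-en-4-yl carbonate
Conditions: NaN(SiMe3)2, THF, −78 °C; Boc2O, → 0 °C
Reagents that add atoms: di-tert-butyl dicarbonate (CC(C)(C)OC(=O)OC(=O)OC(C)(C)C)
Why: Acylation of the sodium alkoxide gives the homoallylic tert-butyl carbonate.

Step 31
Reactants: 35 homoallylic tert-butyl carbonate
Product: 36 (4R,5S,6R)-4-(iodomethyl)-5-methyl-6-[(6R)-6-(TBS-oxy)heptyl]-1,3-dioxan-2-one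
Conditions: IBr, toluene, −85 °C
Reagents that add atoms: iodine monobromide (BrI)
Why: Iodocarbonate cyclisation through a chair transition state with the C43 chain and the CH2I group equatorial should give the 4,6-cis carbonate and so set C41 1,3-syn to C43.

Step 32
Reactants: 36 iodocarbonate
Product: 37 (2S,3R,9R)-9-(TBS-oxy)-2-[(2R)-oxiran-2-yl]decan-3-ol
Conditions: K2CO3, MeOH, rt
Reagents that add atoms: none
Why: Methanolysis of the carbonate and SN2 closure of the C41 alkoxide onto C40 gives the epoxide with C41 unchanged.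

Step 33
Reactants: 37 epoxy alcohol
Product: 38 (2R)-2-[(2R,3R,9R)-3,9-bis(TBS-oxy)decan-2-yl]oxirane
Conditions: TBSCl, imidazole, DMF, rt
Reagents that add atoms: tert-butyldimethylsilyl chloride (CC(C)(C)[Si](C)(C)Cl)
Why: Silylation under non-Lewis-acidic conditions keeps the epoxide intact.

Step 34
Reactants: 39 (S)-(5-oxotetrahydrofuran-2-yl)methyl 4-methylbenzenesulfonate (from L-glutamic acid); 40 1-bromo-5-chloropentane
Product: 42 (R)-5-(6-chlorohexyl)dihydrofuran-2(3H)-one, via Grignard reagent 41 (not isolated)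
Conditions: 40, Mg, THF, rt; then 39, Li2CuCl4 (5 mol%), THF, −78 → −30 °C
Reagents that add atoms: none
Why: Copper-catalysed Grignard–tosylate coupling (Fouquet–Schlosser type) extends the chain at the primary tosylate faster than the lactone is attacked; C31 comes unchanged from the chiral pool.

Step 35
Reactants: 42 (R)-5-(6-chlorohexyl)dihydrofuran-2(3H)-one
Product: 43 (R)-10-chlorodecane-1,4-diol
Conditions: LiBH4, THF, 0 °C → rt
Reagents that add atoms: none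
Why: LiBH4 reduces the lactone to the 1,4-diol and leaves the primary chloride alone.

Step 36
Reactants: 43 (R)-10-chlorodecane-1,4-diol
Product: 44 (R)-1,4-bis(TBS-oxy)-10-chlorodecane
Conditions: TBSCl, imidazole, DMF, rt
Reagents that add atoms: tert-butyldimethylsilyl chloride (CC(C)(C)[Si](C)(C)Cl)
Why: Routine bis-silylation.

Step 37
Reactants: 44 (R)-1,4-bis(TBS-oxy)-10-chlorodecane
Product: 45 (R)-1,4-bis(TBS-oxy)dodec-11-yne
Conditions: LiC≡CH·H2NCH2CH2NH2, NaI (cat.), DMSO, rt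
Reagents that add atoms: lithium acetylide ethylenediamine complex ([Li+].[C-]#C.NCCN)
Why: SN2 displacement of the primary chloride by acetylide installs C38–C39.

Step 38
Reactants: 45 (R)-1,4-bis(TBS-oxy)dodec-11-yne; 38 side-chain epoxide
Product: 46 C28–C50 homopropargylic alcohol (C41–OH free; C28, C31, C43, C49 OTBS; C38≡C39)
Conditions: 45, n-BuLi, THF, −78 °C; BF3·OEt2; then 38, −78 °C
Reagents that add atoms: none
Why: BF3-assisted opening of the terminal epoxide by the lithium acetylide at C40 forms C39–C40 and frees only the C41 hydroxyl.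

Step 39
Reactants: 46 C28–C50 homopropargylic alcohol
Product: 47 C28–C50 (38Z)-alkene
Conditions: H2 (1 atm), Pd/CaCO3 poisoned with Pb(OAc)2 (Lindlar catalyst), quinoline, EtOAc, rt
Reagents that add atoms: none
Why: Lindlar semihydrogenation gives the cis alkene by syn addition of hydrogen.

Step 40
Reactants: 47 C28–C50 (38Z)-alkene
Product: 48 C28,C41-diol
Conditions: HF·pyridine, pyridine, THF, 0 °C
Reagents that add atoms: none
Why: The primary C28 silyl ether should be cleaved selectively over the three secondary ones.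

Step 41
Reactants: 48 C28,C41-diol
Product: 49 C28 iodide with free C41–OH
Conditions: I2 (1.1 equiv), PPh3, imidazole, CH2Cl2, 0 °C
Reagents that add atoms: iodine (II)
Why: Appel-type iodination should be selective for the primary over the hindered secondary alcohol.

Step 42
Reactants: 49 C28 iodide with free C41–OH
Product: 50 South iodide–phosphonate (C41 bis(2,2,2-trifluoroethyl)phosphonoacetate)
Conditions: [bis(2,2,2-trifluoroethoxy)phosphoryl]acetic acid, DCC, DMAP (cat.), CH2Cl2, 0 °C → rt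
Reagents that add atoms: [bis(2,2,2-trifluoroethoxy)phosphoryl]acetic acid (OC(=O)CP(=O)(OCC(F)(F)F)OCC(F)(F)F)
Why: Carbodiimide esterification of phosphonoacetic acids acylates hindered secondary alcohols well.

Step 43
Reactants: 50 South iodide–phosphonate; 29 North (Z)-enal
Product: 51 seco (2Z,4Z)-dienoate (C28 iodide, C27 OPMB)
Conditions: 50, KN(SiMe3)2, 18-crown-6, THF, −78 °C; then 29
Reagents that add atoms: none
Why: Still–Gennari-type HWE olefination should form C2=C3 with Z geometry, the 4Z geometry being carried in from 29.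

Step 44
Reactants: 51 seco (2Z,4Z)-dienoate
Product: 52 C27 primary alcohol
Conditions: DDQ, CH2Cl2/pH 7 buffer, 0 °C
Reagents that add atoms: none
Why: Oxidative PMB cleavage leaves silyl ethers, alkenes, dienoate and iodide intact.

Step 45
Reactants: 52 C27 primary alcohol
Product: 53 seco iodo-aldehyde (C27 = CHO, C28–I)
Conditions: Dess–Martin periodinane, NaHCO3, CH2Cl2, 0 °C → rt
Reagents that add atoms: none
Why: Buffered Dess–Martin oxidation gives the aldehyde without touching the primary iodide.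

Step 46
Reactants: 53 seco iodo-aldehyde
Product: 54 protected macrolactone (27R, C27–OH free, eleven OTBS)
Conditions: CrCl2 (10 equiv), N-{2-[(4R)-4-tert-butyl-4,5-dihydrooxazol-2-yl]-6-methylphenyl}methanesulfonamide (11 equiv), Et3N, MeCN, rt; cobalt phthalocyanine C32H16CoN8 (0.3 equiv); 53 in THF by syringe pump over 12 h (1 mM final)
Reagents that add atoms: none
Why: Proposed new method: CrCl2 reduces cobalt phthalocyanine to monovalent cobalt, which takes the primary C28–I bond to an alkyl radical (through an alkyl–cobalt species); divalent chromium bound to the sulfonamide ligand captures the radical as an alkylchromium reagent of trivalent chromium, which adds to the C27 aldehyde through the closed transition state of the Nozaki–Hiyama–Kishi family. The closest known reaction types are the intermolecular cobalt/chromium-mediated addition of alkyl halides to aldehydes and Ni/Cr macrocyclisations of alkenyl iodides onto aldehydes under chiral sulfonamide control. The 42-membered ring closes in the 42-exo-trig mode, irreversibly, and the product is a saturated carbinol that needs no later adjustment. C27 is the only new stereocentre and is set by the chiral oxazoline–sulfonamide ligand on chromium (Re-face attack gives 27R), since the nearest substrate stereocentres, C23 and C31, are four bonds away on either side. The step needs chemoselectivity, which the reagents secure (alkylchromium species add to aldehydes but not to the dienoate ester, alkenes or silyl ethers, and cobalt activates only the sp3 C–I bond), and ring closure over oligomerisation, which slow addition to high dilution secures. Hydrodeiodination of C28 is the competing path and is held back by dry, aprotic conditions.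

Step 47
Reactants: 54 protected macrolactone
Product: 55 CNP0392687.2
Conditions: HF·pyridine, pyridine, THF, 0 °C → rt
Reagents that add atoms: none
Why: Buffered fluoride-mediated global desilylation should remove all eleven silyl ethers without opening the lactone or isomerising the Z,Z-dienoate.

**Compound list**

1 | propane-1,3-diol | OCCCO | starting material
2 | (4S,6S)-nona-1,8-diene-4,6-diol | C=CC[C@H](O)C[C@@H](O)CC=C | intermediate
3 | (4S,6S)-4,6-bis(TBS-oxy)nona-1,8-diene | C=CC[C@H](O[Si](C)(C)C(C)(C)C)C[C@@H](O[Si](C)(C)C(C)(C)C)CC=C | intermediate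
4 | (3R,5R)-3,5-bis(TBS-oxy)heptanedial | O=CC[C@H](O[Si](C)(C)C(C)(C)C)C[C@@H](O[Si](C)(C)C(C)(C)C)CC=O | intermediate
5 | (3S,5S)-3,5-bis(TBS-oxy)heptane-1,7-diol | OCC[C@H](O[Si](C)(C)C(C)(C)C)C[C@@H](O[Si](C)(C)C(C)(C)C)CCO | intermediate
6 | (4R,6S,8S,10R)-6,8-bis(TBS-oxy)trideca-1,12-diene-4,10-diol | C=CC[C@@H](O)C[C@H](O[Si](C)(C)C(C)(C)C)C[C@@H](O[Si](C)(C)C(C)(C)C)C[C@H](O)CC=C | intermediate
7 | (4R,6S,8S,10R)-4,6,8,10-tetrakis(TBS-oxy)trideca-1,12-diene | C=CC[C@@H](O[Si](C)(C)C(C)(C)C)C[C@H](O[Si](C)(C)C(C)(C)C)C[C@@H](O[Si](C)(C)C(C)(C)C)C[C@H](O[Si](C)(C)C(C)(C)C)CC=C | intermediate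
8 | (3S,5R,7R,9S)-3,5,7,9-tetrakis(TBS-oxy)undecanedial | O=CC[C@@H](O[Si](C)(C)C(C)(C)C)C[C@H](O[Si](C)(C)C(C)(C)C)C[C@@H](O[Si](C)(C)C(C)(C)C)C[C@H](O[Si](C)(C)C(C)(C)C)CC=O | intermediate
9 | (3R,5S,7S,9R)-3,5,7,9-tetrakis(TBS-oxy)undecane-1,11-diol (C7–C17) | OCC[C@@H](O[Si](C)(C)C(C)(C)C)C[C@H](O[Si](C)(C)C(C)(C)C)C[C@@H](O[Si](C)(C)C(C)(C)C)C[C@H](O[Si](C)(C)C(C)(C)C)CCO | intermediate
10 | (3R,5S,7S,9R)-3,5,7,9,11-pentakis(TBS-oxy)undecan-1-ol | OCC[C@@H](O[Si](C)(C)C(C)(C)C)C[C@H](O[Si](C)(C)C(C)(C)C)C[C@@H](O[Si](C)(C)C(C)(C)C)C[C@H](O[Si](C)(C)C(C)(C)C)CCO[Si](C)(C)C(C)(C)C | intermediate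
11 | C5–C17 homoallylic alcohol: C7–OH as in the target, C9/C11/C13/C15 OTBS, primary C17 OTBS, vinyl group on C6 | C=CC[C@H](O)C[C@@H](O[Si](C)(C)C(C)(C)C)C[C@H](O[Si](C)(C)C(C)(C)C)C[C@@H](O[Si](C)(C)C(C)(C)C)C[C@H](O[Si](C)(C)C(C)(C)C)CCO[Si](C)(C)C(C)(C)C | intermediate
12 | C5–C17 hexakis-TBS ether (C7 OTBS) | C=CC[C@H](O[Si](C)(C)C(C)(C)C)C[C@@H](O[Si](C)(C)C(C)(C)C)C[C@H](O[Si](C)(C)C(C)(C)C)C[C@@H](O[Si](C)(C)C(C)(C)C)C[C@H](O[Si](C)(C)C(C)(C)C)CCO[Si](C)(C)C(C)(C)C | intermediate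
13 | C5–C17 aldehyde (C5 = CHO) | O=CC[C@H](O[Si](C)(C)C(C)(C)C)C[C@@H](O[Si](C)(C)C(C)(C)C)C[C@H](O[Si](C)(C)C(C)(C)C)C[C@@H](O[Si](C)(C)C(C)(C)C)C[C@H](O[Si](C)(C)C(C)(C)C)CCO[Si](C)(C)C(C)(C)C | intermediate
14 | C3–C17 ethyl (Z)-enoate (ethyl ester at C3, 4-methyl, 4Z) | CCOC(=O)/C(C)=C\C[C@H](O[Si](C)(C)C(C)(C)C)C[C@@H](O[Si](C)(C)C(C)(C)C)C[C@H](O[Si](C)(C)C(C)(C)C)C[C@@H](O[Si](C)(C)C(C)(C)C)C[C@H](O[Si](C)(C)C(C)(C)C)CCO[Si](C)(C)C(C)(C)C | intermediate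
15 | C3–C17 enoate with free primary C17–OH | CCOC(=O)/C(C)=C\C[C@H](O[Si](C)(C)C(C)(C)C)C[C@@H](O[Si](C)(C)C(C)(C)C)C[C@H](O[Si](C)(C)C(C)(C)C)C[C@@H](O[Si](C)(C)C(C)(C)C)C[C@H](O[Si](C)(C)C(C)(C)C)CCO | intermediate
16 | C3–C17 enoate with C17 = CHO | CCOC(=O)/C(C)=C\C[C@H](O[Si](C)(C)C(C)(C)C)C[C@@H](O[Si](C)(C)C(C)(C)C)C[C@H](O[Si](C)(C)C(C)(C)C)C[C@@H](O[Si](C)(C)C(C)(C)C)C[C@H](O[Si](C)(C)C(C)(C)C)CC=O | intermediate
17 | C3–C19 anti-homoallylic alcohol (C17–OH, C18-methyl, vinyl = C19 plus CH2) | CCOC(=O)/C(C)=C\C[C@H](O[Si](C)(C)C(C)(C)C)C[C@@H](O[Si](C)(C)C(C)(C)C)C[C@H](O[Si](C)(C)C(C)(C)C)C[C@@H](O[Si](C)(C)C(C)(C)C)C[C@H](O[Si](C)(C)C(C)(C)C)C[C@@H](O)[C@@H](C)C=C | intermediate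
18 | C17 TBS ether of 17 | CCOC(=O)/C(C)=C\C[C@H](O[Si](C)(C)C(C)(C)C)C[C@@H](O[Si](C)(C)C(C)(C)C)C[C@H](O[Si](C)(C)C(C)(C)C)C[C@@H](O[Si](C)(C)C(C)(C)C)C[C@H](O[Si](C)(C)C(C)(C)C)C[C@@H](O[Si](C)(C)C(C)(C)C)[C@@H](C)C=C | intermediate
19 | C3–C19 aldehyde (C19 = CHO) | CCOC(=O)/C(C)=C\C[C@H](O[Si](C)(C)C(C)(C)C)C[C@@H](O[Si](C)(C)C(C)(C)C)C[C@H](O[Si](C)(C)C(C)(C)C)C[C@@H](O[Si](C)(C)C(C)(C)C)C[C@H](O[Si](C)(C)C(C)(C)C)C[C@@H](O[Si](C)(C)C(C)(C)C)[C@@H](C)C=O | intermediate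
20 | pentane-1,5-diol | OCCCCCO | starting material
21 | 5-[(4-methoxybenzyl)oxy]pentan-1-ol | OCCCCCOCc1ccc(OC)cc1 | intermediate
22 | (R)-8-[(4-methoxybenzyl)oxy]oct-1-en-4-ol | C=CC[C@H](O)CCCCOCc1ccc(OC)cc1 | intermediate
23 | TBS ether of 22 | C=CC[C@H](O[Si](C)(C)C(C)(C)C)CCCCOCc1ccc(OC)cc1 | intermediate
24 | (R)-3-(TBS-oxy)-7-[(4-methoxybenzyl)oxy]heptanal | O=CC[C@H](O[Si](C)(C)C(C)(C)C)CCCCOCc1ccc(OC)cc1 | intermediate
25 | East vinyl iodide, 1-({[(5R,7Z)-5-(TBS-oxy)-8-iodonon-7-en-1-yl]oxy}methyl)-4-methoxybenzene (C20–C27) | C/C(I)=C/C[C@H](O[Si](C)(C)C(C)(C)C)CCCCOCc1ccc(OC)cc1 | intermediate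
26 | C3–C27 allylic alcohol (C19–OH free, 4Z,20Z, C27 OPMB) | CCOC(=O)/C(C)=C\C[C@H](O[Si](C)(C)C(C)(C)C)C[C@@H](O[Si](C)(C)C(C)(C)C)C[C@H](O[Si](C)(C)C(C)(C)C)C[C@@H](O[Si](C)(C)C(C)(C)C)C[C@H](O[Si](C)(C)C(C)(C)C)C[C@@H](O[Si](C)(C)C(C)(C)C)[C@@H](C)[C@H](O)/C(C)=C\C[C@H](O[Si](C)(C)C(C)(C)C)CCCCOCc1ccc(OC)cc1 | intermediate
27 | C3–C27 ester with C19 OTBS | CCOC(=O)/C(C)=C\C[C@H](O[Si](C)(C)C(C)(C)C)C[C@@H](O[Si](C)(C)C(C)(C)C)C[C@H](O[Si](C)(C)C(C)(C)C)C[C@@H](O[Si](C)(C)C(C)(C)C)C[C@H](O[Si](C)(C)C(C)(C)C)C[C@@H](O[Si](C)(C)C(C)(C)C)[C@@H](C)[C@H](O[Si](C)(C)C(C)(C)C)/C(C)=C\C[C@H](O[Si](C)(C)C(C)(C)C)CCCCOCc1ccc(OC)cc1 | intermediate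
28 | C3–C27 allylic alcohol (C3 = CH2OH) | OC/C(C)=C\C[C@H](O[Si](C)(C)C(C)(C)C)C[C@@H](O[Si](C)(C)C(C)(C)C)C[C@H](O[Si](C)(C)C(C)(C)C)C[C@@H](O[Si](C)(C)C(C)(C)C)C[C@H](O[Si](C)(C)C(C)(C)C)C[C@@H](O[Si](C)(C)C(C)(C)C)[C@@H](C)[C@H](O[Si](C)(C)C(C)(C)C)/C(C)=C\C[C@H](O[Si](C)(C)C(C)(C)C)CCCCOCc1ccc(OC)cc1 | intermediate
29 | North (Z)-enal (C3 = CHO) | O=C/C(C)=C\C[C@H](O[Si](C)(C)C(C)(C)C)C[C@@H](O[Si](C)(C)C(C)(C)C)C[C@H](O[Si](C)(C)C(C)(C)C)C[C@@H](O[Si](C)(C)C(C)(C)C)C[C@H](O[Si](C)(C)C(C)(C)C)C[C@@H](O[Si](C)(C)C(C)(C)C)[C@@H](C)[C@H](O[Si](C)(C)C(C)(C)C)/C(C)=C\C[C@H](O[Si](C)(C)C(C)(C)C)CCCCOCc1ccc(OC)cc1 | intermediate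
30 | (R)-2-methyloxirane | C[C@@H]1CO1 | starting material
31 | (R)-non-8-en-2-ol | C=CCCCCC[C@@H](C)O | intermediate
32 | (R)-tert-butyldimethyl(non-8-en-2-yloxy)silane | C=CCCCCC[C@@H](C)O[Si](C)(C)C(C)(C)C | intermediate
33 | (R)-7-(TBS-oxy)octanal | O=CCCCCC[C@@H](C)O[Si](C)(C)C(C)(C)C | intermediate
34 | (3R,4R,10R)-10-(TBS-oxy)-3-methylundec-1-en-4-ol | C=C[C@@H](C)[C@H](O)CCCCC[C@@H](C)O[Si](C)(C)C(C)(C)C | intermediate
35 | tert-butyl (3R,4R,10R)-10-(TBS-oxy)-3-methylundec-1-en-4-yl carbonate | C=C[C@@H](C)[C@H](OC(=O)OC(C)(C)C)CCCCC[C@@H](C)O[Si](C)(C)C(C)(C)C | intermediate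
36 | (4R,5S,6R)-4-(iodomethyl)-5-methyl-6-[(6R)-6-(TBS-oxy)heptyl]-1,3-dioxan-2-one | IC[C@H]1[C@@H](C)[C@@H](CCCCC[C@@H](C)O[Si](C)(C)C(C)(C)C)OC(=O)O1 | intermediate
37 | (2S,3R,9R)-9-(TBS-oxy)-2-[(2R)-oxiran-2-yl]decan-3-ol | C1O[C@@H]1[C@@H](C)[C@H](O)CCCCC[C@@H](C)O[Si](C)(C)C(C)(C)C | intermediate
38 | (2R)-2-[(2R,3R,9R)-3,9-bis(TBS-oxy)decan-2-yl]oxirane (C40–C50) | C1O[C@@H]1[C@@H](C)[C@H](O[Si](C)(C)C(C)(C)C)CCCCC[C@@H](C)O[Si](C)(C)C(C)(C)C | intermediate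
39 | (S)-(5-oxotetrahydrofuran-2-yl)methyl 4-methylbenzenesulfonate | O=C1CC[C@@H](COS(=O)(=O)c2ccc(C)cc2)O1 | starting material
40 | 1-bromo-5-chloropentane | ClCCCCCBr | starting material
41 | 5-chloropentylmagnesium bromide | ClCCCCC[Mg]Br | intermediate
42 | (R)-5-(6-chlorohexyl)dihydrofuran-2(3H)-one | O=C1CC[C@@H](CCCCCCCl)O1 | intermediate
43 | (R)-10-chlorodecane-1,4-diol | OCCC[C@H](O)CCCCCCCl | intermediate
44 | (R)-1,4-bis(TBS-oxy)-10-chlorodecane | CC(C)(C)[Si](C)(C)OCCC[C@H](O[Si](C)(C)C(C)(C)C)CCCCCCCl | intermediate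
45 | (R)-1,4-bis(TBS-oxy)dodec-11-yne (C28–C39) | CC(C)(C)[Si](C)(C)OCCC[C@H](O[Si](C)(C)C(C)(C)C)CCCCCCC#C | intermediate
46 | C28–C50 homopropargylic alcohol (C41–OH free; C28, C31, C43, C49 OTBS; C38≡C39) | CC(C)(C)[Si](C)(C)OCCC[C@H](O[Si](C)(C)C(C)(C)C)CCCCCCC#CC[C@@H]([C@@H](C)[C@H](O[Si](C)(C)C(C)(C)C)CCCCC[C@@H](C)O[Si](C)(C)C(C)(C)C)O | intermediate
47 | C28–C50 (38Z)-alkene, C41–OH free | CC(C)(C)[Si](C)(C)OCCC[C@H](O[Si](C)(C)C(C)(C)C)CCCCCC/C=C\C[C@@H]([C@@H](C)[C@H](O[Si](C)(C)C(C)(C)C)CCCCC[C@@H](C)O[Si](C)(C)C(C)(C)C)O | intermediate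
48 | C28–C50 diol (C28–OH and C41–OH free) | OCCC[C@H](O[Si](C)(C)C(C)(C)C)CCCCCC/C=C\C[C@@H]([C@@H](C)[C@H](O[Si](C)(C)C(C)(C)C)CCCCC[C@@H](C)O[Si](C)(C)C(C)(C)C)O | intermediate
49 | C28–C50 iodo alcohol (C28–I, C41–OH) | ICCC[C@H](O[Si](C)(C)C(C)(C)C)CCCCCC/C=C\C[C@@H]([C@@H](C)[C@H](O[Si](C)(C)C(C)(C)C)CCCCC[C@@H](C)O[Si](C)(C)C(C)(C)C)O | intermediate
50 | South iodide–phosphonate (C41 bis(2,2,2-trifluoroethyl)phosphonoacetate, C28–I) | ICCC[C@H](O[Si](C)(C)C(C)(C)C)CCCCCC/C=C\C[C@@H]([C@@H](C)[C@H](O[Si](C)(C)C(C)(C)C)CCCCC[C@@H](C)O[Si](C)(C)C(C)(C)C)OC(=O)CP(=O)(OCC(F)(F)F)OCC(F)(F)F | intermediate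
51 | seco (2Z,4Z)-dienoate (C28–I, C27 OPMB, eleven OTBS) | ICCC[C@H](O[Si](C)(C)C(C)(C)C)CCCCCC/C=C\C[C@@H]([C@@H](C)[C@H](O[Si](C)(C)C(C)(C)C)CCCCC[C@@H](C)O[Si](C)(C)C(C)(C)C)OC(=O)/C=C\C(C)=C/C[C@H](O[Si](C)(C)C(C)(C)C)C[C@@H](O[Si](C)(C)C(C)(C)C)C[C@H](O[Si](C)(C)C(C)(C)C)C[C@@H](O[Si](C)(C)C(C)(C)C)C[C@H](O[Si](C)(C)C(C)(C)C)C[C@@H](O[Si](C)(C)C(C)(C)C)[C@@H](C)[C@H](O[Si](C)(C)C(C)(C)C)/C(C)=C\C[C@H](O[Si](C)(C)C(C)(C)C)CCCCOCc1ccc(OC)cc1 | intermediate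
52 | seco dienoate with free C27–OH | ICCC[C@H](O[Si](C)(C)C(C)(C)C)CCCCCC/C=C\C[C@@H]([C@@H](C)[C@H](O[Si](C)(C)C(C)(C)C)CCCCC[C@@H](C)O[Si](C)(C)C(C)(C)C)OC(=O)/C=C\C(C)=C/C[C@H](O[Si](C)(C)C(C)(C)C)C[C@@H](O[Si](C)(C)C(C)(C)C)C[C@H](O[Si](C)(C)C(C)(C)C)C[C@@H](O[Si](C)(C)C(C)(C)C)C[C@H](O[Si](C)(C)C(C)(C)C)C[C@@H](O[Si](C)(C)C(C)(C)C)[C@@H](C)[C@H](O[Si](C)(C)C(C)(C)C)/C(C)=C\C[C@H](O[Si](C)(C)C(C)(C)C)CCCCO | intermediate
53 | seco iodo-aldehyde (C27 = CHO, C28–I) | ICCC[C@H](O[Si](C)(C)C(C)(C)C)CCCCCC/C=C\C[C@@H]([C@@H](C)[C@H](O[Si](C)(C)C(C)(C)C)CCCCC[C@@H](C)O[Si](C)(C)C(C)(C)C)OC(=O)/C=C\C(C)=C/C[C@H](O[Si](C)(C)C(C)(C)C)C[C@@H](O[Si](C)(C)C(C)(C)C)C[C@H](O[Si](C)(C)C(C)(C)C)C[C@@H](O[Si](C)(C)C(C)(C)C)C[C@H](O[Si](C)(C)C(C)(C)C)C[C@@H](O[Si](C)(C)C(C)(C)C)[C@@H](C)[C@H](O[Si](C)(C)C(C)(C)C)/C(C)=C\C[C@H](O[Si](C)(C)C(C)(C)C)CCCC=O | intermediate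
54 | protected macrolactone (42-membered ring, 27R with free C27–OH, OTBS at C7, C9, C11, C13, C15, C17, C19, C23, C31, C43, C49) | CC1=C/C[C@H](O[Si](C)(C)C(C)(C)C)C[C@@H](O[Si](C)(C)C(C)(C)C)C[C@H](O[Si](C)(C)C(C)(C)C)C[C@@H](O[Si](C)(C)C(C)(C)C)C[C@H](O[Si](C)(C)C(C)(C)C)C[C@@H](O[Si](C)(C)C(C)(C)C)[C@@H](C)[C@H](O[Si](C)(C)C(C)(C)C)/C(C)=C\C[C@H](O[Si](C)(C)C(C)(C)C)CCC[C@H](O)CCC[C@H](O[Si](C)(C)C(C)(C)C)CCCCCC/C=C\C[C@@H]([C@@H](C)[C@H](O[Si](C)(C)C(C)(C)C)CCCCC[C@@H](C)O[Si](C)(C)C(C)(C)C)OC(=O)/C=C\1 | intermediate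
55 | CNP0392687.2 | CC1=C/C[C@H](O)C[C@@H](O)C[C@H](O)C[C@@H](O)C[C@H](O)C[C@@H](O)[C@@H](C)[C@H](O)/C(C)=C\C[C@H](O)CCC[C@H](O)CCC[C@H](O)CCCCCC/C=C\C[C@@H]([C@@H](C)[C@H](O)CCCCC[C@@H](C)O)OC(=O)/C=C\1 | target

**Totals**

Total step count: 47. Longest linear sequence: 25 steps (steps 1–16, 22–25, 43–47).

**Steps most likely to fail**

1. Step 46 (Proposed new method). What may go wrong: hydrodeiodination at C28 or intermolecular addition outrunning the 42-membered closure, and weak transfer of the ligand's chirality to C27. Fallback (known reaction types only; sets out from 28 and 50, comes back at 54): the C27–C28 bond is made between two open-chain pieces and the ring is closed at C2=C3 instead. Allylic alcohol 28 is silylated (TBSCl, imidazole, DMF) to the C3 silyl ether F1; DDQ removes the PMB group to give the C27 alcohol F2; Dess–Martin oxidation gives the C27 aldehyde F3. Intermolecular cobalt/chromium-mediated addition of iodide 50 to F3 (CrCl2, cobalt phthalocyanine, the same sulfonamide ligand, DMF/THF) gives the C27 carbinol F4, from which any 27-epimer is removed by chromatography at this open-chain stage. HF·pyridine/pyridine frees the primary allylic alcohol to give the diol F5; MnO2 oxidises only the allylic alcohol to give the enal–phosphonate F6; KN(SiMe3)2/18-crown-6 in THF at −78 °C and high dilution closes the ring by intramolecular Still–Gennari olefination to give 54.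

2. Step 43. What may go wrong: Z-to-E isomerisation of the α-methyl (Z)-enal 29 under the basic conditions, and erosion of Z-selectivity when both partners are large. Fallback (sets out from 29, uses 49, comes back at 51): the ester bond is formed last instead of the C2=C3 bond. Enal 29 is olefinated with the small reagent methyl [bis(2,2,2-trifluoroethoxy)phosphoryl]acetate in excess (KN(SiMe3)2, 18-crown-6, THF, −78 °C) to give the methyl (2Z,4Z)-dienoate F7, whose geometric isomers can be separated at this stage. LiOH (THF/MeOH/H2O) gives the dienoic acid F8, and Shiina esterification (2-methyl-6-nitrobenzoic anhydride, Et3N, DMAP, CH2Cl2) of F8 with iodo alcohol 49 gives 51.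

3. Step 22. What may go wrong: poor facial selectivity at C19 in the addition of the alkenylchromium reagent to the α-methyl aldehyde. Fallback (sets out from 26 obtained as a C19 epimer mixture, comes back at 26): C19 is set by a reagent instead of by the substrate. The mixture is oxidised with Dess–Martin periodinane to the enone F9, which is reduced with BH3·SMe2 under catalysis by the CBS oxazaborolidine of the required handedness (Corey–Bakshi–Shibata reduction, alkenyl as the large group) to give 26 with the 19S configuration.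

**Further compounds**

F1 | step 46 | C3–C27 fragment with C3 primary OTBS and C27 OPMB | CC(C)(C)[Si](C)(C)OC/C(C)=C\C[C@H](O[Si](C)(C)C(C)(C)C)C[C@@H](O[Si](C)(C)C(C)(C)C)C[C@H](O[Si](C)(C)C(C)(C)C)C[C@@H](O[Si](C)(C)C(C)(C)C)C[C@H](O[Si](C)(C)C(C)(C)C)C[C@@H](O[Si](C)(C)C(C)(C)C)[C@@H](C)[C@H](O[Si](C)(C)C(C)(C)C)/C(C)=C\C[C@H](O[Si](C)(C)C(C)(C)C)CCCCOCc1ccc(OC)cc1
F2 | step 46 | C3–C27 fragment with C3 OTBS and free C27–OH | CC(C)(C)[Si](C)(C)OC/C(C)=C\C[C@H](O[Si](C)(C)C(C)(C)C)C[C@@H](O[Si](C)(C)C(C)(C)C)C[C@H](O[Si](C)(C)C(C)(C)C)C[C@@H](O[Si](C)(C)C(C)(C)C)C[C@H](O[Si](C)(C)C(C)(C)C)C[C@@H](O[Si](C)(C)C(C)(C)C)[C@@H](C)[C@H](O[Si](C)(C)C(C)(C)C)/C(C)=C\C[C@H](O[Si](C)(C)C(C)(C)C)CCCCO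
F3 | step 46 | C3–C27 fragment with C3 OTBS and C27 = CHO | CC(C)(C)[Si](C)(C)OC/C(C)=C\C[C@H](O[Si](C)(C)C(C)(C)C)C[C@@H](O[Si](C)(C)C(C)(C)C)C[C@H](O[Si](C)(C)C(C)(C)C)C[C@@H](O[Si](C)(C)C(C)(C)C)C[C@H](O[Si](C)(C)C(C)(C)C)C[C@@H](O[Si](C)(C)C(C)(C)C)[C@@H](C)[C@H](O[Si](C)(C)C(C)(C)C)/C(C)=C\C[C@H](O[Si](C)(C)C(C)(C)C)CCCC=O
F4 | step 46 | open-chain C3–C50 carbinol (27R, C27–OH; C3 OTBS; C41 phosphonoacetate) | CC(C)(C)[Si](C)(C)OC/C(C)=C\C[C@H](O[Si](C)(C)C(C)(C)C)C[C@@H](O[Si](C)(C)C(C)(C)C)C[C@H](O[Si](C)(C)C(C)(C)C)C[C@@H](O[Si](C)(C)C(C)(C)C)C[C@H](O[Si](C)(C)C(C)(C)C)C[C@@H](O[Si](C)(C)C(C)(C)C)[C@@H](C)[C@H](O[Si](C)(C)C(C)(C)C)/C(C)=C\C[C@H](O[Si](C)(C)C(C)(C)C)CCC[C@H](O)CCC[C@H](O[Si](C)(C)C(C)(C)C)CCCCCC/C=C\C[C@@H]([C@@H](C)[C@H](O[Si](C)(C)C(C)(C)C)CCCCC[C@@H](C)O[Si](C)(C)C(C)(C)C)OC(=O)CP(=O)(OCC(F)(F)F)OCC(F)(F)F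
F5 | step 46 | open-chain C3,C27-diol (C3 = CH2OH; C41 phosphonoacetate) | OC/C(C)=C\C[C@H](O[Si](C)(C)C(C)(C)C)C[C@@H](O[Si](C)(C)C(C)(C)C)C[C@H](O[Si](C)(C)C(C)(C)C)C[C@@H](O[Si](C)(C)C(C)(C)C)C[C@H](O[Si](C)(C)C(C)(C)C)C[C@@H](O[Si](C)(C)C(C)(C)C)[C@@H](C)[C@H](O[Si](C)(C)C(C)(C)C)/C(C)=C\C[C@H](O[Si](C)(C)C(C)(C)C)CCC[C@H](O)CCC[C@H](O[Si](C)(C)C(C)(C)C)CCCCCC/C=C\C[C@@H]([C@@H](C)[C@H](O[Si](C)(C)C(C)(C)C)CCCCC[C@@H](C)O[Si](C)(C)C(C)(C)C)OC(=O)CP(=O)(OCC(F)(F)F)OCC(F)(F)F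
F6 | step 46 | open-chain enal–phosphonate (C3 = CHO, C27–OH, C41 phosphonoacetate) | O=C/C(C)=C\C[C@H](O[Si](C)(C)C(C)(C)C)C[C@@H](O[Si](C)(C)C(C)(C)C)C[C@H](O[Si](C)(C)C(C)(C)C)C[C@@H](O[Si](C)(C)C(C)(C)C)C[C@H](O[Si](C)(C)C(C)(C)C)C[C@@H](O[Si](C)(C)C(C)(C)C)[C@@H](C)[C@H](O[Si](C)(C)C(C)(C)C)/C(C)=C\C[C@H](O[Si](C)(C)C(C)(C)C)CCC[C@H](O)CCC[C@H](O[Si](C)(C)C(C)(C)C)CCCCCC/C=C\C[C@@H]([C@@H](C)[C@H](O[Si](C)(C)C(C)(C)C)CCCCC[C@@H](C)O[Si](C)(C)C(C)(C)C)OC(=O)CP(=O)(OCC(F)(F)F)OCC(F)(F)F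
F7 | step 43 | C1–C27 methyl (2Z,4Z)-dienoate (C27 OPMB) | COC(=O)/C=C\C(C)=C/C[C@H](O[Si](C)(C)C(C)(C)C)C[C@@H](O[Si](C)(C)C(C)(C)C)C[C@H](O[Si](C)(C)C(C)(C)C)C[C@@H](O[Si](C)(C)C(C)(C)C)C[C@H](O[Si](C)(C)C(C)(C)C)C[C@@H](O[Si](C)(C)C(C)(C)C)[C@@H](C)[C@H](O[Si](C)(C)C(C)(C)C)/C(C)=C\C[C@H](O[Si](C)(C)C(C)(C)C)CCCCOCc1ccc(OC)cc1
F8 | step 43 | C1–C27 (2Z,4Z)-dienoic acid (C27 OPMB) | OC(=O)/C=C\C(C)=C/C[C@H](O[Si](C)(C)C(C)(C)C)C[C@@H](O[Si](C)(C)C(C)(C)C)C[C@H](O[Si](C)(C)C(C)(C)C)C[C@@H](O[Si](C)(C)C(C)(C)C)C[C@H](O[Si](C)(C)C(C)(C)C)C[C@@H](O[Si](C)(C)C(C)(C)C)[C@@H](C)[C@H](O[Si](C)(C)C(C)(C)C)/C(C)=C\C[C@H](O[Si](C)(C)C(C)(C)C)CCCCOCc1ccc(OC)cc1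
F9 | step 22 | C3–C27 enone (C19 ketone, 20Z) | CCOC(=O)/C(C)=C\C[C@H](O[Si](C)(C)C(C)(C)C)C[C@@H](O[Si](C)(C)C(C)(C)C)C[C@H](O[Si](C)(C)C(C)(C)C)C[C@@H](O[Si](C)(C)C(C)(C)C)C[C@H](O[Si](C)(C)C(C)(C)C)C[C@@H](O[Si](C)(C)C(C)(C)C)[C@@H](C)C(=O)/C(C)=C\C[C@H](O[Si](C)(C)C(C)(C)C)CCCCOCc1ccc(OC)cc1
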